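**Retrosynthetic overview**

1. Numbering: chromanone half O1, C2 (ketal), C3, C4 (C=O), C4a–C8a (ring A); flavan half primed. The strategy rests on ring A: C4a, C5, C6, C7, C8 and C8a, with oxygens on C5, C7 and C8a and the C4 ketone on C4a, are an acylphloroglucinol, the Claisen-folded form of a 3,5,7-triketo ester chain that a 6-(2-oxoalkyl)-4-hydroxy-2-pyrone holds in masked form.
2. Disconnections, last to first: O1–C2 (oxa-Michael of a ring-A hydroxyl onto C2 of a 3-aroylbenzofuran, C3 protonated in the same event); C4a–C8a (pyrone opening and Claisen recyclisation); C4–C4a (acylation of the pyrone dianion by a benzofuran-3-carboxylate).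
3. Earlier bonds: C8'–C3 (Sonogashira coupling), O7'–C2 and C3–C4 (alkoxycarbonylative cyclisation of the o-alkynylphenol), C2'–aryl (asymmetric 1,4-arylation of a chromone, then removal of the C4' oxygen).
4. Ring order: pyran ring of the flavan (already in the chromone; C2' set R) → furan ring → ring A → pyranone ring carrying the cis-fused ketal (C2 S, C3 S).

Key step: step 11

Remark: the sense of induction in steps 3 and 12 is assigned by analogy only; should a pilot run show the opposite sense, the antipodal ligand ((S)-MeO-F12-BIPHEP) or the quinidine-derived pseudo-enantiomer of the thiourea catalyst is used, with the route otherwise unchanged.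

**Route**

Step 1
Reactants: 1 5,7-dihydroxychromone
Product: 2 5-hydroxy-7-(methoxymethoxy)-4H-chromen-4-one
Conditions: MOMCl (1.1 equiv), i-Pr2NEt (1.5 equiv), CH2Cl2/DMF, 0 °C to rt
Reagents that add atoms: chloromethyl methyl ether, COCCl
Why: Williamson-type O-alkylation should occur only at the acidic, non-chelated C7 hydroxyl, because the C5 hydroxyl is held in a hydrogen bond to the C4 carbonyl.

Step 2
Reactants: 2 5-hydroxy-7-(methoxymethoxy)-4H-chromen-4-one
Product: 3 5-(benzyloxy)-7-(methoxymethoxy)-4H-chromen-4-one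
Conditions: BnBr (1.5 equiv), K2CO3 (3 equiv), n-Bu4NI (cat.), DMF, 60 °C
Reagents that add atoms: benzyl bromide, BrCc1ccccc1
Why: Williamson etherification under forcing conditions (polar solvent, iodide catalysis, heat) alkylates the chelated C5 hydroxyl, and the MOM acetal is stable to base.

Step 3
Reactants: 3 5-(benzyloxy)-7-(methoxymethoxy)-4H-chromen-4-one; 4 4-(benzyloxy)phenylboronic acid
Product: 5 (2R)-5-(benzyloxy)-2-[4-(benzyloxy)phenyl]-7-(methoxymethoxy)chroman-4-one
Conditions: [Rh(OH)(cod)]2 (2.5 mol%), (R)-MeO-F12-BIPHEP (5.5 mol%), 4 (2.5 equiv), toluene/H2O (10:1), 40 °C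
Reagents that add atoms: none
Why: Hayashi–Miyaura 1,4-addition of the arylboronic acid to the chromone enone, in which the electron-poor chiral bisphosphine on monovalent rhodium selects the face of C2 during aryl insertion and should set C2 as (R), while the mild temperature avoids ring opening of the flavanone.

Step 4
Reactants: 5 (2R)-5-(benzyloxy)-2-[4-(benzyloxy)phenyl]-7-(methoxymethoxy)chroman-4-one
Product: 6 (2R)-5-(benzyloxy)-2-[4-(benzyloxy)phenyl]-7-(methoxymethoxy)chroman-4-ol (C4 epimers; mainly 2,4-cis)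
Conditions: NaBH4 (2 equiv), MeOH/THF, 0 °C
Reagents that add atoms: none
Why: Borohydride reduction of the aryl ketone, with hydride expected to add mainly trans to the equatorial C2 aryl group; the C4 configuration is of no consequence because C4 becomes CH2 in step 5.

Step 5
Reactants: 6 (2R)-5-(benzyloxy)-2-[4-(benzyloxy)phenyl]-7-(methoxymethoxy)chroman-4-ol
Product: 7 (2R)-5-(benzyloxy)-2-[4-(benzyloxy)phenyl]-7-(methoxymethoxy)chromane
Conditions: Et3SiH (5 equiv), TFA (2 equiv, added last), CH2Cl2, −40 °C
Reagents that add atoms: none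
Why: Ionic hydrogenation, in which the C4 alcohol ionises readily to a cation stabilised by the ortho and para oxygens and is trapped by silane hydride, while at −40 °C neither the MOM acetal nor the C2–O1 benzylic ether should ionise, so C2 keeps its configuration.

Step 6
Reactants: 7 (2R)-5-(benzyloxy)-2-[4-(benzyloxy)phenyl]-7-(methoxymethoxy)chromane
Product: 8 (2R)-5-(benzyloxy)-2-[4-(benzyloxy)phenyl]-8-iodo-7-(methoxymethoxy)chromane
Conditions: NIS (1.05 equiv), DMF, 0 °C, dark
Reagents that add atoms: N-iodosuccinimide, O=C1CCC(=O)N1I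
Why: Electrophilic aromatic iodination of the phloroglucinol-type ring, expected at C8 (between O1 and the 7-alkoxy group), the less hindered of the two free positions and the usual site of halogenation in 5,7-dialkoxyflavans; the mono-oxygenated ring B is far less nucleophilic.

Step 7
Reactants: 8 (2R)-5-(benzyloxy)-2-[4-(benzyloxy)phenyl]-8-iodo-7-(methoxymethoxy)chromane; 9 1-(benzyloxy)-4-ethynylbenzene
Product: 10 (2R)-5-(benzyloxy)-2-[4-(benzyloxy)phenyl]-8-{[4-(benzyloxy)phenyl]ethynyl}-7-(methoxymethoxy)chromane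
Conditions: PdCl2(PPh3)2 (5 mol%), CuI (10 mol%), Et3N/DMF (1:1), 60 °C, degassed
Reagents that add atoms: none
Why: Sonogashira coupling of the aryl iodide with the terminal alkyne; O7 stays protected as its MOM ether so that the alkyne cannot cyclise early to a 3-unsubstituted benzofuran.

Step 8
Reactants: 10 (2R)-5-(benzyloxy)-2-[4-(benzyloxy)phenyl]-8-{[4-(benzyloxy)phenyl]ethynyl}-7-(methoxymethoxy)chromane
Product: 11 (2R)-5-(benzyloxy)-2-[4-(benzyloxy)phenyl]-8-{[4-(benzyloxy)phenyl]ethynyl}chroman-7-ol
Conditions: 3 M aq. HCl (cat.), MeOH/THF, 45 °C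
Reagents that add atoms: none
Why: Acid-catalysed acetal methanolysis removes the MOM group, and the benzyl ethers, the flavan ether and the diarylalkyne should tolerate dilute HCl at this temperature.

Step 9
Reactants: 11 (2R)-5-(benzyloxy)-2-[4-(benzyloxy)phenyl]-8-{[4-(benzyloxy)phenyl]ethynyl}chroman-7-ol
Product: 12 methyl (2R)-5-(benzyloxy)-2,8-bis[4-(benzyloxy)phenyl]-3,4-dihydro-2H-furo[2,3-h]chromene-9-carboxylate
Conditions: PdI2 (5 mol%), thiourea (20 mol%), CBr4 (5 equiv), Cs2CO3 (3 equiv), CO (1 atm), MeOH, 40 °C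
Reagents that add atoms: carbon monoxide, [C-]#[O+]; methanol, CO
Why: Oxidative alkoxycarbonylative heteroannulation, in which divalent palladium activates the alkyne for 5-endo-dig attack by the phenol oxygen, the 3-benzofuranylpalladium species inserts CO and is intercepted by methanol, and CBr4 reoxidises zerovalent palladium, the thiourea ligand holding back simple protodepalladation.

Step 10
Reactants: 12 methyl (2R)-5-(benzyloxy)-2,8-bis[4-(benzyloxy)phenyl]-3,4-dihydro-2H-furo[2,3-h]chromene-9-carboxylate; 13 4-hydroxy-6-methyl-2-pyrone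
Product: 15 6-{2-[(2R)-5-(benzyloxy)-2,8-bis[4-(benzyloxy)phenyl]-3,4-dihydro-2H-furo[2,3-h]chromen-9-yl]-2-oxoethyl}-4-hydroxy-2H-pyran-2-one, via pyrone dianion dilithium salt 14 (not isolated)
Conditions: 13 (3 equiv), LDA (6.2 equiv), THF, −78 °C, 1 h; then 12, −78 to 0 °C; aq. HCl
Reagents that add atoms: none
Why: Claisen-type acylation of a dianion, the more basic carbanion at the C6 methyl of the 4-oxido-2-pyrone attacking the ester carbonyl; the dianion is used in excess because the product, with its doubly activated CH2, is deprotonated as it forms.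

Step 11
Reactants: 15 6-{2-[(2R)-5-(benzyloxy)-2,8-bis[4-(benzyloxy)phenyl]-3,4-dihydro-2H-furo[2,3-h]chromen-9-yl]-2-oxoethyl}-4-hydroxy-2H-pyran-2-one
Product: 17 [(2R)-5-(benzyloxy)-2,8-bis[4-(benzyloxy)phenyl]-3,4-dihydro-2H-furo[2,3-h]chromen-9-yl](2,4,6-trihydroxyphenyl)methanone, via magnesium chelate of the methyl triketo ester 16 (not isolated)
Conditions: Mg(OMe)2 (10 equiv), MeOH/THF (3:1), 65 °C; then cold 1 M HCl
Reagents that add atoms: none
Why: Methoxide opens the lactone of 15 at the pyrone carbonyl to give the magnesium-chelated methyl 3,5,7-triketo ester 16, whose carbanion at the CH2 between the aryl ketone and the next ketone (future C4a) attacks the ester carbon (future C8a) in a Claisen condensation, expels methoxide and enolises to the aromatic 2,4,6-trihydroxyphenyl ketone. The closest known reaction is the magnesium methoxide recyclisation of 6-(2-oxoalkyl)-4-hydroxy-2-pyrones and of 3,5,7-triketo esters to acylphloroglucinols. Ring A closes in the 6-exo-trig mode, the enolate carbon adding to the exocyclic ester C=O. No stereocentre is formed, and the (R) flavan centre is not enolisable and stays as set. The step needs Claisen folding to win over aldol folding (ester α-carbon onto the aryl ketone) and over retro-Claisen cleavage by methoxide. This should hold because in methanol the ester remains an ester and is the one carbonyl not tied up as a magnesium enolate, while the aryl ketone is a hindered benzofuran-3-yl ketone flanked by the 2-aryl group and the peri oxygen and deactivated as a vinylogous ester.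

Step 12
Reactants: 17 [(2R)-5-(benzyloxy)-2,8-bis[4-(benzyloxy)phenyl]-3,4-dihydro-2H-furo[2,3-h]chromen-9-yl](2,4,6-trihydroxyphenyl)methanone
Product: 18 tri-O-benzyl ether of the target (benzyl on the flavan C5' oxygen and on both 4-hydroxyphenyl groups; cis-fused ketal; C2 S; C3 S; C2' R)
Conditions: 9-amino-9-deoxy-epi-quinine N'-[3,5-bis(trifluoromethyl)phenyl]thiourea (10 mol%), toluene/CH2Cl2, 4 Å molecular sieves, 0 °C; cold filtration through silica
Reagents that add atoms: none
Why: Proposed new method: the quinuclidine nitrogen deprotonates one of the two equivalent ortho hydroxyls of ring A while the thiourea hydrogen-bonds the C4 carbonyl, the phenoxide adds 6-endo-trig to C2, the β-carbon of the vinylogous ester embedded in the benzofuran, and the ammonium ion protonates the C3 enolate on the convex face, so that the catalyst's choice of the C2 face should fix the ketal carbon as (S) and the only strain-free, cis ring fusion should fix C3 as (S), the remote (R) flavan centre giving no useful bias; the closest known reactions are the cinchona-thiourea-catalysed intramolecular oxa-Michael closure of o-hydroxyaryl enones to flavanones and chromanones and dearomatising Michael additions to nitro-activated benzofurans, and the step goes beyond them in breaking the furan aromaticity of an acyl-activated benzofuran, a cost set against the ketal formed at C2 and the relief of the twisted, tetra-ortho-substituted diaryl ketone.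

Step 13
Reactants: 18 tri-O-benzyl ether of the target
Product: 19 CNP0179743.1 (cis-fused ketal; C2 S; C3 S; C2' R)
Conditions: H2 (1 atm), 10% Pd/C, EtOAc/MeOH, rt
Reagents that add atoms: none
Why: Hydrogenolysis of the three aryl benzyl ethers under neutral conditions, in which the hindered ketal C–O bonds at C2 and the flavan C2'–O1' bond are expected to survive as they do in debenzylations of flavans and ketal-linked proanthocyanidins, and the absence of acid or base avoids reopening of the ketal through the C3 enol, so no stereocentre is touched.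

**Compound list**

1 | 5,7-dihydroxychromone | O=c1ccoc2cc(O)cc(O)c12 | starting material
2 | 5-hydroxy-7-(methoxymethoxy)-4H-chromen-4-one | O=c1ccoc2cc(OCOC)cc(O)c12 | intermediate
3 | 5-(benzyloxy)-7-(methoxymethoxy)-4H-chromen-4-one | O=c1ccoc2cc(OCOC)cc(OCc3ccccc3)c12 | intermediate
4 | 4-(benzyloxy)phenylboronic acid | OB(O)c1ccc(OCc2ccccc2)cc1 | starting material
5 | (2R)-5-(benzyloxy)-2-[4-(benzyloxy)phenyl]-7-(methoxymethoxy)chroman-4-one | O=C1C[C@H](c2ccc(OCc3ccccc3)cc2)Oc2cc(OCOC)cc(OCc3ccccc3)c12 | intermediate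
6 | (2R)-5-(benzyloxy)-2-[4-(benzyloxy)phenyl]-7-(methoxymethoxy)chroman-4-ol (C4 epimers, mainly 2,4-cis; C4 left undefined) | OC1C[C@H](c2ccc(OCc3ccccc3)cc2)Oc2cc(OCOC)cc(OCc3ccccc3)c12 | intermediate
7 | (2R)-5-(benzyloxy)-2-[4-(benzyloxy)phenyl]-7-(methoxymethoxy)chromane | COCOc1cc(OCc2ccccc2)c2c(c1)O[C@@H](c1ccc(OCc3ccccc3)cc1)CC2 | intermediate
8 | (2R)-5-(benzyloxy)-2-[4-(benzyloxy)phenyl]-8-iodo-7-(methoxymethoxy)chromane | COCOc1cc(OCc2ccccc2)c2c(c1I)O[C@@H](c1ccc(OCc3ccccc3)cc1)CC2 | intermediate
9 | 1-(benzyloxy)-4-ethynylbenzene | C#Cc1ccc(OCc2ccccc2)cc1 | starting material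
10 | (2R)-5-(benzyloxy)-2-[4-(benzyloxy)phenyl]-8-{[4-(benzyloxy)phenyl]ethynyl}-7-(methoxymethoxy)chromane | COCOc1cc(OCc2ccccc2)c2c(c1C#Cc1ccc(OCc3ccccc3)cc1)O[C@@H](c1ccc(OCc3ccccc3)cc1)CC2 | intermediate
11 | (2R)-5-(benzyloxy)-2-[4-(benzyloxy)phenyl]-8-{[4-(benzyloxy)phenyl]ethynyl}chroman-7-ol | Oc1cc(OCc2ccccc2)c2c(c1C#Cc1ccc(OCc3ccccc3)cc1)O[C@@H](c1ccc(OCc3ccccc3)cc1)CC2 | intermediate
12 | methyl (2R)-5-(benzyloxy)-2,8-bis[4-(benzyloxy)phenyl]-3,4-dihydro-2H-furo[2,3-h]chromene-9-carboxylate | COC(=O)c1c(-c2ccc(OCc5ccccc5)cc2)oc2cc(OCc5ccccc5)c3c(c12)O[C@@H](c1ccc(OCc5ccccc5)cc1)CC3 | intermediate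
13 | 4-hydroxy-6-methyl-2-pyrone | Cc1cc(O)cc(=O)o1 | starting material
14 | dilithium salt of the dianion of 13 (4-oxido, 6-CH2 carbanion) | [Li+].[Li+].[CH2-]c1cc([O-])cc(=O)o1 | intermediate (not isolated)
15 | 6-{2-[(2R)-5-(benzyloxy)-2,8-bis[4-(benzyloxy)phenyl]-3,4-dihydro-2H-furo[2,3-h]chromen-9-yl]-2-oxoethyl}-4-hydroxy-2H-pyran-2-one | O=C(Cc1cc(O)cc(=O)o1)c1c(-c2ccc(OCc5ccccc5)cc2)oc2cc(OCc5ccccc5)c3c(c12)O[C@@H](c1ccc(OCc5ccccc5)cc1)CC3 | intermediate
16 | methyl 7-[(2R)-5-(benzyloxy)-2,8-bis[4-(benzyloxy)phenyl]-3,4-dihydro-2H-furo[2,3-h]chromen-9-yl]-3,5,7-trioxoheptanoate, present as its magnesium enolate chelate (drawn as the neutral ester) | COC(=O)CC(=O)CC(=O)CC(=O)c1c(-c2ccc(OCc5ccccc5)cc2)oc2cc(OCc5ccccc5)c3c(c12)O[C@@H](c1ccc(OCc5ccccc5)cc1)CC3 | intermediate (not isolated)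
17 | [(2R)-5-(benzyloxy)-2,8-bis[4-(benzyloxy)phenyl]-3,4-dihydro-2H-furo[2,3-h]chromen-9-yl](2,4,6-trihydroxyphenyl)methanone | O=C(c1c(O)cc(O)cc1O)c1c(-c2ccc(OCc5ccccc5)cc2)oc2cc(OCc5ccccc5)c3c(c12)O[C@@H](c1ccc(OCc5ccccc5)cc1)CC3 | intermediate
18 | tri-O-benzyl ether of the target; cis-fused ketal, C2 S, C3 S, C2' R | O=C1c2c(O)cc(O)cc2O[C@@]2(c3ccc(OCc6ccccc6)cc3)Oc3cc(OCc6ccccc6)c4c(c3[C@@H]12)O[C@@H](c1ccc(OCc6ccccc6)cc1)CC4 | intermediate
19 | CNP0179743.1; cis-fused ketal, C2 S, C3 S, C2' R | O=C1c2c(O)cc(O)cc2O[C@@]2(c3ccc(O)cc3)Oc3cc(O)c4c(c3[C@@H]12)O[C@@H](c1ccc(O)cc1)CC4 | target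

**Step count and risks**

Total steps: 13. Longest linear sequence: 13 steps (1 to 19); compounds 4, 9 and 13 are bought and enter directly.

Steps most likely to fail:

1. Step 12 (the proposed new method). The closure breaks the aromatic furan, and whether the ketal or the open benzofuran ketone is the more stable isomer is not known. Re-opening through the C3 enolate (loss of the ring-A phenoxide, or of the flavan O7' phenoxide) may therefore compete with the addition or undo it, and in doing so wash out the face selection made by the catalyst. The fallback sets out from 17 and gives up catalyst control. The closure is run under the classical buffered conditions that interconvert 2'-hydroxychalcones and flavanones (NaOAc, EtOH/THF, 60 °C) until the composition no longer changes. Because the flavan centre is already fixed, 18 and the ketal-ring epimer of 18 (C2 R, C3 R, C2' R) F1 are diastereomers and are separated by preparative chromatography. F1 and recovered 17 are returned to the same conditions, so an unfavourable position of equilibrium is met by recycling. The fallback comes back to the route at 18.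

2. Step 11 (key step). After lactone opening the chain may fold by aldol attack of the ester α-carbon on the aryl ketone, it may lose the aroyl group by retro-Claisen cleavage, or the pyrone anion may resist methoxide altogether. The fallback sets out from 12 and brings ring A in intact instead of building it. Phloroglucinol is protected (MOMCl, i-Pr2NEt) as 1,3,5-tris(methoxymethoxy)benzene F2. Directed ortho-lithiation (n-BuLi, THF, 0 °C) gives 2,4,6-tris(methoxymethoxy)phenyllithium F3, which adds to ester 12. The tetra-ortho-substituted ketone so formed, [(2R)-5-(benzyloxy)-2,8-bis[4-(benzyloxy)phenyl]-3,4-dihydro-2H-furo[2,3-h]chromen-9-yl][2,4,6-tris(methoxymethoxy)phenyl]methanone F4, is too hindered to add a second aryllithium. Methanolic HCl then removes the three MOM groups, and the fallback comes back to the route at 17.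

3. Step 10. The stabilised dianion may add too slowly to the hindered, vinylogous-carbonate ester and be used up by proton transfer from the product. The fallback sets out from 12 and forms the C4–C4a bond by aldol addition to an aldehyde, adjusting the oxidation level afterwards. DIBAL-H reduction gives the alcohol [(2R)-5-(benzyloxy)-2,8-bis[4-(benzyloxy)phenyl]-3,4-dihydro-2H-furo[2,3-h]chromen-9-yl]methanol F5. MnO2 oxidation gives the aldehyde (2R)-5-(benzyloxy)-2,8-bis[4-(benzyloxy)phenyl]-3,4-dihydro-2H-furo[2,3-h]chromene-9-carbaldehyde F6. Addition of dianion 14 gives the aldol adduct 6-{2-[(2R)-5-(benzyloxy)-2,8-bis[4-(benzyloxy)phenyl]-3,4-dihydro-2H-furo[2,3-h]chromen-9-yl]-2-hydroxyethyl}-4-hydroxy-2H-pyran-2-one F7 as a carbinol epimer mixture. MnO2 oxidation of this heterobenzylic alcohol brings the fallback back to the route at 15.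

**Further compounds**

F1 | step 12 | ketal-ring epimer of 18 (C2 R, C3 R, C2' R) | O=C1c2c(O)cc(O)cc2O[C@]2(c3ccc(OCc6ccccc6)cc3)Oc3cc(OCc6ccccc6)c4c(c3[C@H]12)O[C@@H](c1ccc(OCc6ccccc6)cc1)CC4
F2 | step 11 | 1,3,5-tris(methoxymethoxy)benzene | COCOc1cc(OCOC)cc(OCOC)c1
F3 | step 11 | 2,4,6-tris(methoxymethoxy)phenyllithium | [Li]c1c(OCOC)cc(OCOC)cc1OCOC
F4 | step 11 | [(2R)-5-(benzyloxy)-2,8-bis[4-(benzyloxy)phenyl]-3,4-dihydro-2H-furo[2,3-h]chromen-9-yl][2,4,6-tris(methoxymethoxy)phenyl]methanone | O=C(c1c(OCOC)cc(OCOC)cc1OCOC)c1c(-c2ccc(OCc5ccccc5)cc2)oc2cc(OCc5ccccc5)c3c(c12)O[C@@H](c1ccc(OCc5ccccc5)cc1)CC3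
F5 | step 10 | [(2R)-5-(benzyloxy)-2,8-bis[4-(benzyloxy)phenyl]-3,4-dihydro-2H-furo[2,3-h]chromen-9-yl]methanol | OCc1c(-c2ccc(OCc5ccccc5)cc2)oc2cc(OCc5ccccc5)c3c(c12)O[C@@H](c1ccc(OCc5ccccc5)cc1)CC3
F6 | step 10 | (2R)-5-(benzyloxy)-2,8-bis[4-(benzyloxy)phenyl]-3,4-dihydro-2H-furo[2,3-h]chromene-9-carbaldehyde | O=Cc1c(-c2ccc(OCc5ccccc5)cc2)oc2cc(OCc5ccccc5)c3c(c12)O[C@@H](c1ccc(OCc5ccccc5)cc1)CC3
F7 | step 10 | 6-{2-[(2R)-5-(benzyloxy)-2,8-bis[4-(benzyloxy)phenyl]-3,4-dihydro-2H-furo[2,3-h]chromen-9-yl]-2-hydroxyethyl}-4-hydroxy-2H-pyran-2-one (carbinol epimers) | OC(Cc1cc(O)cc(=O)o1)c1c(-c2ccc(OCc5ccccc5)cc2)oc2cc(OCc5ccccc5)c3c(c12)O[C@@H](c1ccc(OCc5ccccc5)cc1)CC3
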